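**Retrosynthetic overview**

- The target is an achiral benzene ring: C1 (OMe), C2 (H), C3 (2-phenylethyl), C4 (OMe), C5 (OMe), C6 (3-hydroxy-3-methylbutyl). The plan rests on the 1,3-relationship of the C1 and C5 oxygens across the alkylated C6, which is the pattern of a cyclohexane-1,3-dione alkylated at its central carbon. The C4 oxygen is carried in on the central carbon of a methoxymalonate.
- Target ⇐ triethylsilyl ether of the tertiary alcohol ⇐ double O-methylation of a 4-methoxyresorcinol ⇐ one dehydrogenation of a 4-methoxycyclohexane-1,3-dione ⇐ loss of the surplus ester.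
- The only ring made is the future benzene ring. It is closed by a Michael–Claisen annulation of dimethyl 2-methoxymalonate onto an E-enone, forming C3–C4 and then C5–C6, and is aromatised three steps later.
- The enone comes from a directed aldol and dehydration between 3-phenylpropanal and the silylated hydrate of 6-methylhept-5-en-2-one.

Key step: step 5

Remark on the chemistry: the target has no stereocentre, so the sp3 centres that arise on the way are carried as mixtures and are erased by enolisation or aromatisation.

**Step 1**
Reactants: 1 6-methylhept-5-en-2-one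
Product: 2 6-hydroxy-6-methylheptan-2-one
Conditions: 35% aq H2SO4, 0 °C → rt; NaHCO3 work-up
Reagents that add atoms: water, O
Why: Markovnikov acid-catalysed hydration, in which protonation of the trisubstituted alkene gives the tertiary cation that water captures; no stereocentre is formed.

**Step 2**
Reactants: 2 6-hydroxy-6-methylheptan-2-one
Product: 3 6-methyl-6-(triethylsilyloxy)heptan-2-one
Conditions: Et3SiCl, imidazole, DMAP (cat.), DMF, rt → 40 °C
Reagents that add atoms: chlorotriethylsilane, CC[Si](Cl)(CC)CC
Why: Silylation through the N-silylimidazolium species caps the tertiary alcohol as a base-stable ether, so that it cannot consume base or later close onto the neighbouring ring carbonyl or enol to a six-membered cyclic enol ether.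

**Step 3**
Reactants: 3 6-methyl-6-(triethylsilyloxy)heptan-2-one; 4 3-phenylpropanal
Product: 6 rac-3-hydroxy-9-methyl-1-phenyl-9-(triethylsilyloxy)decan-5-one, via lithium enolate 5 (not isolated)
Conditions: LiN(i-Pr)2 (1.1 equiv), THF, −78 °C, 3 added slowly; then 4, −78 °C; AcOH/THF quench at −78 °C
Reagents that add atoms: lithium diisopropylamide, [Li+].CC(C)[N-]C(C)C (lithium carried only in 5)
Why: Directed crossed aldol addition, in which irreversible kinetic deprotonation by the hindered amide at −78 °C takes a methyl proton in preference to a methylene proton and the preformed enolate adds to the aldehyde faster than it exchanges protons; the carbinol centre forms racemic and is removed in step 4.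

**Step 4**
Reactants: 6 rac-3-hydroxy-9-methyl-1-phenyl-9-(triethylsilyloxy)decan-5-one
Product: 8 (E)-9-methyl-1-phenyl-9-(triethylsilyloxy)dec-3-en-5-one, via beta-mesyloxy ketone 7 (not isolated)
Conditions: MsCl, Et3N, CH2Cl2, 0 °C; then DBU, rt
Reagents that add atoms: methanesulfonyl chloride, CS(=O)(=O)Cl (atoms carried only in 7)
Why: Mesylation of the only free (secondary) alcohol followed by E1cB elimination should give the conjugated enone as its thermodynamically favoured E isomer.

**Step 5**
Reactants: 8 (E)-9-methyl-1-phenyl-9-(triethylsilyloxy)dec-3-en-5-one; 9 dimethyl 2-methoxymalonate (1.3 equiv)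
Product: 11 methyl 1-methoxy-2,4-dioxo-3-[3-methyl-3-(triethylsilyloxy)butyl]-6-(2-phenylethyl)cyclohexane-1-carboxylate (diastereomer mixture, largely enolised), via Michael adduct 10 (not isolated)
Conditions: NaOMe (1.5 equiv), MeOH, rt → reflux; then AcOH to pH 5, 0 °C
Reagents that add atoms: none
Why: Methoxide deprotonates 9 and the stabilised, soft methoxymalonate anion adds reversibly to the beta-carbon of E-enone 8 (C3–C4 bond) to give keto diester 10, after which equilibration of the ketone enolates lets the C6 enolate acylate on one of the two ester groups (C5–C6 bond) with loss of methoxide. This is the malonate Michael–Claisen (Dieckmann-type) annulation used for 5-substituted cyclohexane-1,3-diones, run here with a 2-alkoxy-substituted malonate. The single ring, the future benzene ring, closes by a 6-(enolendo)-exo-trig acylation. The new sp3 centres C3, C4 and C6 form without control and need none, since C6 is enolised at once and C3 and C4 become aromatic carbons in step 7. The step needs 1,4- over 1,2-addition, which the delocalised malonate anion and the reversibility of carbonyl addition secure, and acylation from C6 and not C2, which is secured because only the C6 enolate reaches an ester through a six-membered transition state while C2 would close a four-membered ring. Deprotonation of the product at C6 to the beta-diketone enolate is the thermodynamic sink that draws the crowded Michael equilibrium forward, and the same enolate shields the C5 carbonyl from retro-Claisen cleavage.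

**Step 6**
Reactants: 11 methyl 1-methoxy-2,4-dioxo-3-[3-methyl-3-(triethylsilyloxy)butyl]-6-(2-phenylethyl)cyclohexane-1-carboxylate
Product: 13 4-methoxy-2-[3-methyl-3-(triethylsilyloxy)butyl]-5-(2-phenylethyl)cyclohexane-1,3-dione (diastereomer mixture, enolised), via beta-keto acid 12 (not isolated)
Conditions: 2 M aq NaOH, MeOH, 60 °C; 0 °C, 1 M HCl to pH 4, toluene extraction; toluene, 70 °C
Reagents that add atoms: water, O (oxygen carried only in 12)
Why: Saponification takes place on the dione enolate, which blocks ring-opening, and the liberated beta-keto acid 12 should lose CO2 through the usual cyclic six-membered transition state; the acid is set free cold and decarboxylated in the organic phase so that the tertiary silyl ether does not meet warm aqueous acid.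

**Step 7**
Reactants: 13 4-methoxy-2-[3-methyl-3-(triethylsilyloxy)butyl]-5-(2-phenylethyl)cyclohexane-1,3-dione
Product: 16 4-methoxy-2-[3-methyl-3-(triethylsilyloxy)butyl]-5-(2-phenylethyl)benzene-1,3-diol, via bis(trimethylsilyloxy)cyclohexadiene 14 (not isolated), via bis(trimethylsilyl) aryl ether 15 (not isolated)
Conditions: Me3SiOTf (2.4 equiv), Et3N, CH2Cl2, 0 °C → rt, pentane extraction; DDQ (1.05 equiv), 2,4,6-collidine, toluene, 0 °C → rt, filter; K2CO3 (cat.), MeOH, 0 °C, argon
Reagents that add atoms: trimethylsilyl trifluoromethanesulfonate, C[Si](C)(C)OS(=O)(=O)C(F)(F)F (silyl groups carried only in 14 and 15)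
Why: Double enol silylation of the 1,3-dione with silyl triflate and amine should give the 1,3-bis(silyloxy)cyclohexa-1,3-diene, which DDQ dehydrogenates by hydride abstraction from the allylic C3/C4 positions and proton loss, as in the quinone aromatisation of cyclohexadienes and silyl dienol ethers; the regioisomeric diene converges on the same arene, and the aryl silyl ethers guard the electron-rich diol against over-oxidation until the mild methanolysis.

**Step 8**
Reactants: 16 4-methoxy-2-[3-methyl-3-(triethylsilyloxy)butyl]-5-(2-phenylethyl)benzene-1,3-diol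
Product: 17 triethyl({2-methyl-4-[2,3,6-trimethoxy-4-(2-phenylethyl)phenyl]butan-2-yl}oxy)silane
Conditions: MeI (3 equiv), K2CO3, DMF, rt, argon
Reagents that add atoms: iodomethane, CI
Why: Williamson O-methylation of both phenoxides under mild carbonate conditions, which leave the tertiary silyl ether untouched.

**Step 9**
Reactants: 17 triethyl({2-methyl-4-[2,3,6-trimethoxy-4-(2-phenylethyl)phenyl]butan-2-yl}oxy)silane
Product: 18 2-methyl-4-[2,3,6-trimethoxy-4-(2-phenylethyl)phenyl]butan-2-ol (CNP0309409.0)
Conditions: Bu4NF, THF, rt → 40 °C; water work-up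
Reagents that add atoms: none
Why: Fluoride-driven desilylation (strong Si–F bond) frees the tertiary alcohol without acid, so it can neither ionise nor eliminate.

**Compound list**

1 | 6-methylhept-5-en-2-one | CC(=O)CCC=C(C)C | starting material
2 | 6-hydroxy-6-methylheptan-2-one | CC(=O)CCCC(C)(C)O | intermediate
3 | 6-methyl-6-(triethylsilyloxy)heptan-2-one | CC(=O)CCCC(C)(C)O[Si](CC)(CC)CC | intermediate
4 | 3-phenylpropanal | O=CCCc1ccccc1 | starting material
5 | lithium 6-methyl-6-(triethylsilyloxy)hept-1-en-2-olate | [Li+].[O-]C(=C)CCCC(C)(C)O[Si](CC)(CC)CC | intermediate (not isolated)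
6 | rac-3-hydroxy-9-methyl-1-phenyl-9-(triethylsilyloxy)decan-5-one | O=C(CC(O)CCc1ccccc1)CCCC(C)(C)O[Si](CC)(CC)CC | intermediate
7 | 9-methyl-5-oxo-1-phenyl-9-(triethylsilyloxy)decan-3-yl methanesulfonate (racemic) | CS(=O)(=O)OC(CCc1ccccc1)CC(=O)CCCC(C)(C)O[Si](CC)(CC)CC | intermediate (not isolated)
8 | (E)-9-methyl-1-phenyl-9-(triethylsilyloxy)dec-3-en-5-one | O=C(/C=C/CCc1ccccc1)CCCC(C)(C)O[Si](CC)(CC)CC | intermediate
9 | dimethyl 2-methoxymalonate | COC(C(=O)OC)C(=O)OC | starting material
10 | dimethyl 2-methoxy-2-[9-methyl-5-oxo-1-phenyl-9-(triethylsilyloxy)decan-3-yl]propanedioate (racemic) | COC(=O)C(OC)(C(=O)OC)C(CCc1ccccc1)CC(=O)CCCC(C)(C)O[Si](CC)(CC)CC | intermediate (not isolated)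
11 | methyl 1-methoxy-2,4-dioxo-3-[3-methyl-3-(triethylsilyloxy)butyl]-6-(2-phenylethyl)cyclohexane-1-carboxylate (diastereomer mixture) | COC(=O)C1(OC)C(CCc2ccccc2)CC(=O)C(CCC(C)(C)O[Si](CC)(CC)CC)C1=O | intermediate
12 | 1-methoxy-2,4-dioxo-3-[3-methyl-3-(triethylsilyloxy)butyl]-6-(2-phenylethyl)cyclohexane-1-carboxylic acid (diastereomer mixture) | OC(=O)C1(OC)C(CCc2ccccc2)CC(=O)C(CCC(C)(C)O[Si](CC)(CC)CC)C1=O | intermediate (not isolated)
13 | 4-methoxy-2-[3-methyl-3-(triethylsilyloxy)butyl]-5-(2-phenylethyl)cyclohexane-1,3-dione (diastereomer mixture) | COC1C(CCc2ccccc2)CC(=O)C(CCC(C)(C)O[Si](CC)(CC)CC)C1=O | intermediate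
14 | 6-methoxy-2-[3-methyl-3-(triethylsilyloxy)butyl]-5-(2-phenylethyl)-1,3-bis(trimethylsilyloxy)cyclohexa-1,3-diene (diastereomer mixture; drawn as the regioisomer enolised toward the ring CH2) | COC1C(CCc2ccccc2)C=C(O[Si](C)(C)C)C(CCC(C)(C)O[Si](CC)(CC)CC)=C1O[Si](C)(C)C | intermediate (not isolated)
15 | 4-methoxy-2-[3-methyl-3-(triethylsilyloxy)butyl]-5-(2-phenylethyl)-1,3-bis(trimethylsilyloxy)benzene | COc1c(CCc2ccccc2)cc(O[Si](C)(C)C)c(CCC(C)(C)O[Si](CC)(CC)CC)c1O[Si](C)(C)C | intermediate (not isolated)
16 | 4-methoxy-2-[3-methyl-3-(triethylsilyloxy)butyl]-5-(2-phenylethyl)benzene-1,3-diol | COc1c(CCc2ccccc2)cc(O)c(CCC(C)(C)O[Si](CC)(CC)CC)c1O | intermediate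
17 | triethyl({2-methyl-4-[2,3,6-trimethoxy-4-(2-phenylethyl)phenyl]butan-2-yl}oxy)silane | COc1cc(CCc2ccccc2)c(OC)c(OC)c1CCC(C)(C)O[Si](CC)(CC)CC | intermediate
18 | 2-methyl-4-[2,3,6-trimethoxy-4-(2-phenylethyl)phenyl]butan-2-ol | COc1cc(CCc2ccccc2)c(OC)c(OC)c1CCC(C)(C)O | target

**Step count and risks**

Total step count: 9. Longest linear sequence: 9 steps (1 → 18).

Steps most likely to fail:

1. Step 5. The conjugate addition creates a crowded quaternary carbon and may revert before the ring closes, leaving base-induced self-condensation of the enone to take over. Fallback, from 8 back to 13: the oxygenated carbon is delivered irreversibly as a silyl ketene acetal. Methyl methoxyacetate is converted with LiN(i-Pr)2 and Me3SiCl in THF at −78 °C into 1,2-dimethoxy-1-(trimethylsilyloxy)ethene F1. A Mukaiyama–Michael addition of this acetal to 8 with catalytic Sc(OTf)3 in CH2Cl2 at −78 °C should give methyl 2-methoxy-9-methyl-3-(2-phenylethyl)-9-(triethylsilyloxy)-5-(trimethylsilyloxy)dec-4-enoate F2. Mild hydrolysis of its enol ether (aqueous citric acid, THF, 0 °C) should give methyl 2-methoxy-9-methyl-5-oxo-3-(2-phenylethyl)-9-(triethylsilyloxy)decanoate F3. This delta-keto ester is closed by the same C5–C6 Claisen acylation with KOt-Bu in THF, followed by acidification to pH 4, and gives dione 13 directly with no ester to remove.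

2. Step 7. The double enol silylation may stop halfway, the quinone may form adducts with the diene or oxidise further, and the freed electron-rich diol may oxidise in air. Fallback, from 14 back to 16: the two-electron oxidation is delivered through selenium. Diene 14 is treated with PhSeCl in CH2Cl2 at −78 °C, which should attack the terminal diene carbon and, after aqueous work-up, give 4-methoxy-2-[3-methyl-3-(triethylsilyloxy)butyl]-5-(2-phenylethyl)-6-(phenylselanyl)cyclohexane-1,3-dione F4. Oxidation with H2O2 in CH2Cl2/pyridine at 0 °C → rt and syn-elimination of the selenoxide toward the C3 hydrogen should give a hydroxydienone that tautomerises to resorcinol 16.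

3. Step 6. The hindered ester may hydrolyse slowly, and the triethylsilyl group may be lost during hydrolysis or acidification, after which the freed tertiary alcohol could close onto the enolised dione under acid. Fallback, from 11 back to 13: a non-hydrolytic Krapcho dealkoxycarbonylation (LiCl, wet DMSO, about 130 °C). Chloride removes the ester methyl group by SN2 attack, and the carboxylate loses CO2 in the same flask. The material never passes through an acidified aqueous phase, and no new isolable compound is involved.

**Further compounds**

F1 | step 5 | 1,2-dimethoxy-1-(trimethylsilyloxy)ethene (E/Z mixture) | COC=C(OC)O[Si](C)(C)C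
F2 | step 5 | methyl 2-methoxy-9-methyl-3-(2-phenylethyl)-9-(triethylsilyloxy)-5-(trimethylsilyloxy)dec-4-enoate (isomer mixture) | COC(=O)C(OC)C(CCc1ccccc1)C=C(O[Si](C)(C)C)CCCC(C)(C)O[Si](CC)(CC)CC
F3 | step 5 | methyl 2-methoxy-9-methyl-5-oxo-3-(2-phenylethyl)-9-(triethylsilyloxy)decanoate (diastereomer mixture) | COC(=O)C(OC)C(CCc1ccccc1)CC(=O)CCCC(C)(C)O[Si](CC)(CC)CC
F4 | step 7 | 4-methoxy-2-[3-methyl-3-(triethylsilyloxy)butyl]-5-(2-phenylethyl)-6-(phenylselanyl)cyclohexane-1,3-dione (diastereomer mixture) | COC1C(CCc2ccccc2)C([Se]c2ccccc2)C(=O)C(CCC(C)(C)O[Si](CC)(CC)CC)C1=O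
F0 | step 6 | none | none
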